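**False level.** A curve gone flat tempts you to call it equilibrium, after which the order of addition cannot matter.

| flask | first end groups | second end groups | protic impurity | remark | time |
|---|---|---|---|---|---|
| cedar | 0.050 M | 0.055 M | 0.015 M | run made earlier |  |
| alder | 0.050 M | 0.028 M | 0.015 M | run made earlier |  |
| elm | 0.050 M | 0.11 M | 0.015 M | run made earlier |  |
| oak | 0.025 M | 0.055 M | 0.015 M | run made earlier |  |
| dusk | 0.050 M | 0.0550 M | 0.0150 M | everything together at the start | 2.0 d |
| midnight | 0.050 M | 0.0550 M (fed, over 10 h) | 0.0150 M | all else is in the flask from the start; the feed brings no volume worth counting | 2.0 d |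
| winter | 0.050 M (fed, over 10 h) | 0.0550 M | 0.0150 M | all else is in the flask from the start; the feed brings no volume worth counting | 2.0 d |

| run | time / h | links / % | first end groups / % |
|---|---|---|---|
| cedar | 2.50 | 7.7 | 91.7 |
| cedar | 4.00 | 10.5 | 89.7 |
| cedar | 8.00 | 13.3 | 86.5 |
| cedar | 15.0 | 16.7 | 83.8 |
| cedar | 30.0 | 18.1 | 80.6 |
| alder | 3.00 | 5.3 | 94.4 |
| alder | 10.0 | 10.7 | 91.2 |
| alder | 20.0 | 10.9 | 88.7 |
| alder | 30.0 | 11.7 | 88.0 |
| alder | 40.0 | 11.3 | 87.9 |
| elm | 3.00 | 14.5 | 85.7 |
| elm | 10.0 | 21.1 | 79.0 |
| elm | 20.0 | 24.7 | 75.0 |
| elm | 30.0 | 26.4 | 73.0 |
| elm | 40.0 | 27.3 | 72.4 |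
| oak | 3.00 | 9.4 | 89.4 |
| oak | 10.0 | 15.7 | 84.2 |
| oak | 20.0 | 19.7 | 80.5 |
| oak | 30.0 | 19.8 | 78.0 |
| oak | 40.0 | 22.0 | 78.3 |

(each reading ± 0.5 percentage points)

* which flask leads in amount of links, in percent of the first end groups charged ("all alike" within 1.5 percentage points) (dusk / midnight / winter / all alike)
* how much links is there at the end, in percent of the first end groups charged: dusk
* how much links is there at the end, in percent of the first end groups charged: midnight
* how much links is there at the end, in percent of the first end groups charged: winter

- the numbers in the tables scatter with a standard deviation of 0.5 percentage points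

**The clock.** First end groups lost match links gained, so try a pseudo-first-order reading. By 30.0 h cedar reads 0.216 in exposure X, the logarithm of charged over remaining first end groups. Oak, with half cedar's first end groups, reads slightly more by 40.0 h, 0.245. So X moves little with first end groups. Dusk repeats cedar's charges, so I put its links at about 19.4%.

**Winter's bracket.** In winter, each dose of first end groups collects the exposure still to come. Cedar's X, averaged over the 10 h feed, is 0.106. Subtracting it from cedar's last value gives a rough floor of 10.4%; subtracting it from oak's gives a rough ceiling of 12.9%.

**Midnight's bracket.** Let e be X per charge of second end groups: elm 2.94 M⁻¹, cedar 3.92 M⁻¹, alder 4.61 M⁻¹. The feed needs 5.09 h to deliver alder's charge, longer than the 4.00 h by which cedar reads half its exposure. So I expect midnight to stay lean, and alder's e gives a rough floor of 22.4%. Each halving of the charge adds to e, each step being 0.695 of the one before, as read from these runs. Summing such steps gives e = 6.17 M⁻¹ and a rough ceiling of 28.8%. I expect midnight to lead.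

**The forecast.** It said all alike, with dusk 19%, midnight 18.8% and winter 18.8%, since “the order of addition should not matter if there is time to get there”; its midnight lies below my floor and its winter above my ceiling.

**The result.** The leader is midnight: links stand at dusk 19.5%, midnight 25.8%, winter 11.1%.

    second end groups + protic impurity → quenched reagent (k = 0.210 M⁻¹ min⁻¹)
    first end groups + second end groups → links + released group (k = 0.0190 M⁻¹ min⁻¹)
    2 second end groups → self-condensation product (k = 0.0790 M⁻¹ min⁻¹)

**What stood.** Midnight's exposure came to 0.298 and winter's to 0.117, against cedar's 0.216. In winter, half of the self-condensation turnover up to the asked time was done by 1.10 h, far sooner than half of the link turnover at 0.424 d, with the feed lasting 10 h. At the end of that feed, winter held 0.0170 M of self-condensation product and 9.82% of its second end groups. Winter's exposure over cedar's is 0.544; applied to alder's e, it gives links of 3.45% for the winter neighbour with 0.014 M of second end groups, whose links stood at 3.41%.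

(The runs come from a simulation with constants of no real substance, noise included.)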